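At late times Saturday's flask stood still, 50.7 % at 20.0 h and 50.2 % at 30.0 h, within the scatter of 0.5 percentage points. I began from that stop.

| flask | starting material | partner | protic impurity | temperature | remark | time |
|---|---|---|---|---|---|---|
| Tuesday's | 0.075 M | 0.11 M | 0.020 M | 35 °C | run made earlier |  |
| Saturday's | 0.16 M | 0.11 M | 0.020 M | 55 °C | run made earlier |  |
| Wednesday's | 0.10 M | 0.10 M | 0.020 M | 35 °C | run made earlier |  |
| winter | 0.10 M | 0.110 M | 0.0200 M | 70 °C |  | 2.5 d |
| autumn | 0.10 M | 0.0800 M | 0.0300 M | 40 °C |  | 2.5 d |
| midnight | 0.10 M | 0.110 M | 0.0200 M | 40 °C |  | 2.5 d |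
| dusk | 0.060 M | 0.110 M | 0.0200 M | 40 °C |  | 2.5 d |

Tuesday's run (percent of the starting material charged): time / d: target / % = 0.208: 3.3; 0.333: 8.1; 0.500: 13.0; 0.625: 16.9; 1.04: 27.8; 1.67: 41.4; 2.50: 53.3

Saturday's run (percent of the starting material charged): time / h: target / % = 1.33: 9.8; 5.00: 33.1; 8.00: 41.0; 12.0: 45.7; 20.0: 50.7; 25.0: 50.5; 30.0: 50.2

Wednesday's run (percent of the starting material charged): time / d: target / % = 0.500: 12.4; 1.04: 24.1; 1.67: 36.4; 2.08: 42.3; 2.50: 46.7

(scatter of a reading: 0.5 percentage points)

- all flasks from highest to lowest amount of target, in percent of the starting material charged, at 2.5 d (winter / autumn / midnight / dusk)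
- the amount of target, in percent of the starting material charged of the flask you put first, at 2.5 d
- the amount of target, in percent of the starting material charged of the flask you put last, at 2.5 d

- no earlier run changes the charge of protic impurity; that part of a forecast is a guess

I built the flask up one process at a time, with amounts as fractions of the starting material charged. With the main step alone, one partner makes one target, so the partner charged is a ceiling. On Saturday's charge that ceiling was 0.688, well above the reading.

Next I let each protic impurity take one partner, which is a guess, as no run changes that charge. This gives the usable share, partner charged less impurity charged, over starting material charged; below one, it marks partner as the limiting reagent. For autumn the main step gives 0.800, and the usable share is 0.500.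

Saturday's usable share was 0.562. The rest of that flask I couldn't see, so I lumped it into one factor, the reading over the share:

0.898 of the share reached on Saturday

0.898 × 0.500 = 44.9 % for autumn

I used this factor on autumn alone, as its share stands close to Saturday's. The shares also rank the flasks. Midnight and winter stand level at 0.900, and the share can't part them. Dusk has 1.50, above one, so its ceiling is the whole charge. Autumn is lowest.

The forecast gave dusk > midnight > winter > autumn, with 68 % for the first flask and 45 % for the last, and it said “Autumn is limited by partner”.

The flasks gave dusk > midnight > winter > autumn, with 73.1 % and 44.1 %, so the forecast's top stood 5.1 points under the result.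

    starting material → intermediate (k = 0.0360 h⁻¹, Ea = 102 kJ mol⁻¹)
    partner + intermediate → target (k = 3.90 M⁻¹ h⁻¹, Ea = 69.0 kJ mol⁻¹)
    2 intermediate → homo product (k = 7.40 M⁻¹ h⁻¹, Ea = 74.0 kJ mol⁻¹)
    partner + protic impurity → quenched reagent (k = 1.30 M⁻¹ h⁻¹, Ea = 77.0 kJ mol⁻¹)
    partner → decomposition product (k = 4.00 × 10⁻⁵ h⁻¹, Ea = 129 kJ mol⁻¹)
    intermediate → side product (k = 0.00290 h⁻¹, Ea = 123 kJ mol⁻¹)
    (constants at 40 °C)

At 2.5 d autumn's 44.1 % lay under its usable share of 50.0 %. Left until 25.0 d, it reached 49.5 %, still under that share, with 1.37 % of its partner charge remaining. The depletion of partner is the largest single effect on autumn's number: with partner held at its charge, autumn gives 70.9 % instead of 44.1 %. The impurity's loss of partner is a part of the reason: without that step autumn gives 57.1 %.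

Take dusk's neighbour with 0.44 M of partner. Its usable share is 7.00, so the ceiling is the whole charge, less the 11.5 % still standing as starting material at the asked time: 88.5 %. The flask gives 87.4 %.

The runs were computed for substances that don't exist, and the scatter is random.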